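The north-east vessel, stirred at constant volume, got everything at the start; the other flasks are dosed beside it.

| flask | D | X | Z | time | remark |
|---|---|---|---|---|---|
| north-west | 0.020 M | 0.950 equiv (in portions, 2, over 3.0 d) | 1.20 equiv | 15 d | first portion at the start, last at 3.0 d |
| south-west | 0.020 M | 0.950 equiv (fed, over 3.0 d) | 1.20 equiv | 15 d | all else is in the flask from the start; the feed brings no volume worth counting |
| north-east | 0.020 M | 0.950 equiv | 1.20 equiv | 15 d | everything together at the start |
| north | 0.020 M (fed, over 3.0 d) | 0.950 equiv | 1.20 equiv | 15 d | all else is in the flask from the start; the feed brings no volume worth counting |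

    D + Z.D.X → E (k1 = 4.9 M⁻¹ h⁻¹)
    X ⇌ G (K2 = 0.61, k2 = 0.075 h⁻¹)
    D + Z → D.Z (k3 = 0.40 M⁻¹ h⁻¹)
    D + X → D.X (k4 = 2.5 M⁻¹ h⁻¹)
    Z + D.X → Z.D.X (k5 = 1.1 M⁻¹ h⁻¹)

- the flask with the highest amount of Z.D.X, in percent of the D charged ("all alike" if they lie within 1.5 percentage points) (north-west / south-west / north-east / north / all alike)
- final Z.D.X, as a percentage of the D charged, in north-west
- final Z.D.X, as a percentage of the D charged, in south-west
- final Z.D.X, as a percentage of the D charged, in north-east
- final Z.D.X, as a percentage of the D charged, in north

- a species is counted by the D in it: one E counts as two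
- run time (north-west): 15 d

You take over the bench, so here is my own reckoning for north-east. X has a half-life of 0.39 d towards G by the forward step alone, shorter than the 3.0 d half-life of D by step 3 alone, so I count free X as its charge over one plus K2. With X and Z held as charged, which is rough, D then behaves pseudo-first-order: it enters D.X at 0.0295 h⁻¹ and, counting step 3 as well, leaves at 0.0391 h⁻¹, while D.X becomes Z.D.X at 0.0264 h⁻¹.

At 26.9 % of the D charge, with Z as charged, a Z.D.X lasts under D as long as a D.X lasts under Z; call this the hand-over share. Above it I count Z.D.X as lost, below it as kept. By this reckoning D reaches it after 1.40 d, when D.X holds 33.2 % of the D charged, and that is what I expect to find as Z.D.X. Add no D: with D as charged, Z.D.X has a half-life of 0.29 d by step 1 alone, short against the 15 d run. For the dosed flasks I commit to no number.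

The forecast names north, with 31 % in north-west, 28 % in south-west, 34 % in north-east and 38 % in north, holding that “feeding D keeps free D low against plentiful X and Z”.

The simulation puts north-east first at 35.4 %, then north at 31.1 %, south-west at 29.5 % and north-west at 25.0 %. North-east is not quite at rest: at 15.0 d D stands at 0 %, below the hand-over share, and by 150 d Z.D.X reaches 36.6 % as D.X falls from 1.21 % to 0 %, with E still 41.9 %. In the neighbour with 2.40 equiv of X, dosed like north-west, I reckon from the first portion that D enters D.X at 0.0373 h⁻¹ and reaches the hand-over share after 1.17 d, before the last portion at 3.0 d, with 37.9 % of the D charged in D.X. Computed, it ends at 47.1 %.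

The constants are assumed.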